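The numbers in the tables are calculated from invented constants.

Grey and blue, each charged with 0.95 equiv of Ly, still show Rx at their last readings, 10 % and 3 %, while violet with 1.4 equiv shows less, 0 %. These are the runs, and this is the flask we want to foresee:

| flask | Rx | Ly | remark | time |
|---|---|---|---|---|
| grey | 0.025 M | 0.95 equiv | run made earlier |  |
| blue | 0.10 M | 0.95 equiv | run made earlier |  |
| violet | 0.050 M | 1.4 equiv | run made earlier |  |
| flask | 0.050 M | 0.950 equiv |  | 15 min |

| run | time / min | Ju / % | Rx / % |
|---|---|---|---|
| grey | 4.00 | 56 | 37 |
| grey | 8.00 | 90 | 12 |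
| grey | 10.0 | 93 | 13 |
| grey | 15.0 | 93 | 7 |
| grey | 20.0 | 92 | 10 |
| blue | 1.33 | 94 | 5 |
| blue | 2.50 | 95 | 3 |
| blue | 5.00 | 97 | 6 |
| blue | 10.0 | 94 | 2 |
| blue | 20.0 | 93 | 3 |
| violet | 4.00 | 99 | 0 |
| violet | 8.00 | 99 | 0 |
| violet | 10.0 | 96 | 0 |
| violet | 15.0 | 101 | 1 |
| violet | 20.0 | 101 | 0 |

(standard deviation of a reading: 2 percentage points)

- reactions considered so far: Rx + Ly + Zu -> Ju + 2 Zu; Rx + Ly -> Ju + Zu
- the reaction counts as stopped when no species that holds the Rx changes by six tenths of a point or more over the second half of the time

- at 15 min, what has stopped the reaction, if anything has (all of Rx has reacted / Ly has run out first / it is still moving)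
- the Ju standing at 15 min, as a percentage of the Rx charged

We build the flask one process at a time, reckoning with what is left and not with what is made. Take first the plain step, in which one Rx and one Ly give one Ju and one Zu: Ly is the limiting reagent at 0.950 equiv, so the share of charged Rx that finds no Ly is 5.00 %, the remainder, one minus the equivalents of Ly, and Ju can reach 95.0 %.

Now add the step carried by Zu. It also spends one Ly per Rx, so the remainder stays where it was and the clock changes: grey shows 90 % Ju at 8.00 min, and blue shows 94 % at 1.33 min. The flask's Rx lies between theirs, so we place its stop between those times, earlier than 15 min.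

Last, the readings themselves: violet still shows 101 % Ju at 20.0 min, so we allow no loss of Ju, and grey's last Ju lies 3 percentage points under the reckoned ceiling, against a scatter of 2 points. The forecast says Ly has run out first, with Ju at 95 % (range 93.5 % to 96 %), on the ground that “Ly is limiting at 0.95 equiv”.

In the flask at 15 min the outcome is that Ly has run out first, with Ju at 95.0 %, on these equations:

    Rx + Ly + Zu → Ju + 2 Zu (k = 64.0 /M²/s)
    Rx + Ly → Ju + Zu (k = 0.00160 /M/s)

Rx stands in the flask at 5.01 %, the remainder we reckoned, beside 0.00905 % of the Ly charge. At that moment the Zu-carried step in the flask has a half-life of 1.5 min for Ly against 15 h for Rx. In the same flask charged with 0.380 equiv of Ly, the remainder comes to 62.0 %, and at 15.0 min that flask shows Rx at 62.0 %.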